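**Plan**

- Retrosynthetic cuts, in order: C7'–H of the benzylic carbinol (back to an aryl ketone), C3–CH2Ar (lactone enolate plus benzylic bromide), O1–C5 of the lactone (oxygen insertion into a cyclobutanone), aryl–C7' (aryl Grignard plus nitrile). Numbering: lactone O1, C2 (C=O), C3, C4, C5 (OCH2); C7' is the carbinol carbon on C4.
- Enabling feature: ring carbons C2–C3–C4–C5 are closed into the lactone only through O1, and C4 carries two oxygenated carbons (C5 and C7') that are both γ to C2. With O1 removed, C3 still CH2 and the C7' ketone masked as an achiral dioxolane, the ring is a cyclobutanone with a mirror plane through C=O and C4, so its two α-CH2 groups are enantiotopic.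
- Forward: aryl ketone on a methylidenecyclobutane, dioxolane, alkene cleavage to the cyclobutanone, catalytic enantioselective Baeyer–Villiger ring expansion (the only ring-forming event), trans benzylation at C3, debenzylation, ketal hydrolysis, ketone reduction.
- Stereochemistry: C4 is set by the chiral catalyst in the ring expansion; C3 is relayed from C4 by anti alkylation; C7' is relayed from C4 by Felkin–Anh hydride addition.
- Inserting oxygen next to a CH2 places the ring oxygen on C5 and never on C7', a choice that lactonization of a diol acid would leave open.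

Key step: step 4

Assumption: the absolute sense of induction of the chiral catalyst is not derived here; the ligand antipode that gives the stated configuration is used.

**Route**

Step 1
Reactants: 1 3-methylidenecyclobutane-1-carbonitrile; 2 (3,4-dimethoxyphenyl)magnesium bromide
Product: 4 (3,4-dimethoxyphenyl)(3-methylidenecyclobutyl)methanone, via bromomagnesium ketimine 3 (not isolated)
Conditions: 2 (1.3 equiv), CuBr·SMe2 (5 mol %), THF, 0 → 60 °C; then 2 M HCl, 0 °C → rt
Reagents that add atoms: water, O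
Why: Addition of an aryl Grignard reagent to a nitrile stops at the N-magnesio ketimine 3, which cannot add a second equivalent and is hydrolysed by dilute acid to the aryl ketone, while the exocyclic alkene is inert to the organometallic and to brief cold aqueous acid.

Step 2
Reactants: 4 (3,4-dimethoxyphenyl)(3-methylidenecyclobutyl)methanone
Product: 5 2-(3,4-dimethoxyphenyl)-2-(3-methylidenecyclobutyl)-1,3-dioxolane
Conditions: TMSOCH2CH2OTMS (2 equiv), TMSOTf (5 mol %), CH2Cl2, −78 → 0 °C; pyridine quench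
Reagents that add atoms: 1,2-bis(trimethylsilyloxy)ethane, C[Si](C)(C)OCCO[Si](C)(C)C
Why: Silyl-triflate-catalysed ketalization with the bis-silyl glycol is driven by formation of hexamethyldisiloxane, proceeds through an oxocarbenium ion stabilised by the dimethoxyaryl group, and is mild enough not to move the exocyclic double bond into the ring; the dioxolane makes the side chain achiral and non-enolisable.

Step 3
Reactants: 5 2-(3,4-dimethoxyphenyl)-2-(3-methylidenecyclobutyl)-1,3-dioxolane
Product: 7 3-[2-(3,4-dimethoxyphenyl)-1,3-dioxolan-2-yl]cyclobutan-1-one, via vicinal diol 6 (not isolated)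
Conditions: OsO4 (2 mol %), NaIO4 (4 equiv), 2,6-lutidine, dioxane/H2O 3:1, rt
Reagents that add atoms: osmium tetroxide, O=[Os](=O)(=O)=O; sodium periodate, [Na+].[O-][I](=O)(=O)=O
Why: Lemieux–Johnson oxidation: catalytic osmium tetroxide dihydroxylates the only alkene to diol 6, which periodate cleaves in situ to the cyclobutanone and formaldehyde, while the lutidine buffer protects the dioxolane and the reagent pair leaves the dimethoxyarene untouched.

Step 4
Reactants: 7 3-[2-(3,4-dimethoxyphenyl)-1,3-dioxolan-2-yl]cyclobutan-1-one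
Product: 9 (4R)-4-[2-(3,4-dimethoxyphenyl)-1,3-dioxolan-2-yl]oxolan-2-one, via Criegee adduct 8 (not isolated)
Conditions: Sc(OTf)3 (5 mol %), C2-symmetric amino-acid-derived N,N'-dioxide bis(2,6-diisopropylanilide) ligand (6 mol %, antipode giving R), dried m-CPBA (1.2 equiv), EtOAc, −20 °C
Reagents that add atoms: m-chloroperoxybenzoic acid, OOC(=O)c1cccc(Cl)c1
Why: The Sc(III)–N,N'-dioxide complex activates the carbonyl of 7, the peracid adds to give Criegee adduct 8, and the ring CH2 lying antiperiplanar to the O–O bond migrates from carbon to oxygen with loss of 3-chlorobenzoate, which forms the O1–C5 bond of the lactone. The closest known reaction type is the catalytic enantioselective Baeyer–Villiger desymmetrization of prochiral 3-substituted cyclobutanones. The five-membered lactone is closed by ring expansion, a 1,2-shift of a ring carbon to the peroxide oxygen within the four-membered ring, not by an exo or endo cyclization of a chain. The only new stereocenter, C4 of 9, is the former mirror-plane carbon of 7 and becomes stereogenic because the chiral complex allows only one of the two enantiotopic CH2–C(=O) bonds to migrate. The step needs chemoselectivity for the strained ketone over the electron-rich arene and the acid-labile dioxolane, which the strain-accelerated peracid addition at −20 °C in dry ethyl acetate should secure, and it needs no regiocontrol, because both carbons that can migrate are CH2, so the ring oxygen must end on CH2 and never on the benzylic carbon.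

Step 5
Reactants: 10 [4-(benzyloxy)-3-methoxyphenyl]methanol
Product: 11 1-(benzyloxy)-4-(bromomethyl)-2-methoxybenzene
Conditions: PBr3 (0.4 equiv), Et2O, 0 °C; used at once
Reagents that add atoms: phosphorus tribromide, BrP(Br)Br
Why: Conversion of a primary benzylic alcohol into the bromide with phosphorus tribromide (SN2 on the phosphite ester) is routine and leaves the aryl benzyl ether intact.

Step 6
Reactants: 9 (4R)-4-[2-(3,4-dimethoxyphenyl)-1,3-dioxolan-2-yl]oxolan-2-one; 11 1-(benzyloxy)-4-(bromomethyl)-2-methoxybenzene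
Product: 13 (3R,4R)-3-[4-(benzyloxy)-3-methoxybenzyl]-4-[2-(3,4-dimethoxyphenyl)-1,3-dioxolan-2-yl]oxolan-2-one, via lithium enolate 12 (not isolated)
Conditions: LiHMDS (1.1 equiv), THF, −78 °C; then 11 (1.2 equiv), DMPU, −78 → −40 °C
Reagents that add atoms: none
Why: Alkylation of a γ-butyrolactone lithium enolate with a benzylic bromide: the planar enolate 12 is attacked on the face opposite the very bulky C4 dioxolanyl substituent, which sets C3 as R and trans to C4, and the C4 hydrogen is not acidic because the ketone is masked.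

Step 7
Reactants: 13 (3R,4R)-3-[4-(benzyloxy)-3-methoxybenzyl]-4-[2-(3,4-dimethoxyphenyl)-1,3-dioxolan-2-yl]oxolan-2-one
Product: 14 (3R,4R)-4-[2-(3,4-dimethoxyphenyl)-1,3-dioxolan-2-yl]-3-(4-hydroxy-3-methoxybenzyl)oxolan-2-one
Conditions: H2 (1 atm), 10% Pd/C, EtOAc, rt
Reagents that add atoms: none
Why: Catalytic hydrogenolysis cleaves the aryl benzyl ether under neutral conditions that leave the lactone and the dioxolane intact, and it is placed before the benzylic alcohol exists because that C–O bond would be hydrogenolysed as well.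

Step 8
Reactants: 14 (3R,4R)-4-[2-(3,4-dimethoxyphenyl)-1,3-dioxolan-2-yl]-3-(4-hydroxy-3-methoxybenzyl)oxolan-2-one
Product: 15 (3R,4R)-4-(3,4-dimethoxybenzoyl)-3-(4-hydroxy-3-methoxybenzyl)oxolan-2-one
Conditions: 1 M HCl, THF, rt
Reagents that add atoms: water, O
Why: Acid-catalysed hydrolysis of a ketal whose oxocarbenium ion is stabilised by the dimethoxyaryl group should be fast at room temperature; no base is present, so the new ketone cannot eliminate the ring acyloxy group, and any enolisation at C4 returns the more stable trans lactone.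

Step 9
Reactants: 15 (3R,4R)-4-(3,4-dimethoxybenzoyl)-3-(4-hydroxy-3-methoxybenzyl)oxolan-2-one
Product: 17 (3R,4R)-4-[(S)-(3,4-dimethoxyphenyl)(hydroxy)methyl]-3-(4-hydroxy-3-methoxybenzyl)oxolan-2-one, via dilithium alkoxide phenoxide 16 (not isolated)
Conditions: L-Selectride (2.5 equiv), THF, −78 °C; AcOH, −78 °C; aq NH4Cl
Reagents that add atoms: none
Why: Felkin–Anh addition of a bulky hydride: with the C4–C3 bond (the larger ring arm, which carries the benzyl group) anti to the incoming hydride and the aryl group beside the C4 hydrogen, hydride should reach the carbonyl face that gives the S carbinol, and the cold acetic acid quench protonates alkoxide 16 before it can attack the lactone carbonyl.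

**Compound list**

1 | 3-methylidenecyclobutane-1-carbonitrile | C=C1CC(C#N)C1 | starting material
2 | (3,4-dimethoxyphenyl)magnesium bromide (THF solution) | COc1ccc([Mg]Br)cc1OC | starting material
3 | N-bromomagnesio ketimine of 4 | C=C1CC(C1)C(=N[Mg]Br)c1ccc(OC)c(OC)c1 | intermediate
4 | (3,4-dimethoxyphenyl)(3-methylidenecyclobutyl)methanone | C=C1CC(C1)C(=O)c1ccc(OC)c(OC)c1 | intermediate
5 | 2-(3,4-dimethoxyphenyl)-2-(3-methylidenecyclobutyl)-1,3-dioxolane | C=C1CC(C1)C2(OCCO2)c3ccc(OC)c(OC)c3 | intermediate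
6 | 3-[2-(3,4-dimethoxyphenyl)-1,3-dioxolan-2-yl]-1-(hydroxymethyl)cyclobutan-1-ol (cis/trans, both achiral) | OCC1(O)CC(C1)C2(OCCO2)c3ccc(OC)c(OC)c3 | intermediate
7 | 3-[2-(3,4-dimethoxyphenyl)-1,3-dioxolan-2-yl]cyclobutan-1-one | O=C1CC(C1)C2(OCCO2)c3ccc(OC)c(OC)c3 | intermediate
8 | Criegee adduct: 3-[2-(3,4-dimethoxyphenyl)-1,3-dioxolan-2-yl]-1-hydroxycyclobutyl 3-chloroperoxybenzoate | OC1(OOC(=O)c2cccc(Cl)c2)CC(C1)C3(OCCO3)c4ccc(OC)c(OC)c4 | intermediate
9 | (4R)-4-[2-(3,4-dimethoxyphenyl)-1,3-dioxolan-2-yl]oxolan-2-one | O=C1OC[C@@H](C1)C2(OCCO2)c3ccc(OC)c(OC)c3 | intermediate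
10 | [4-(benzyloxy)-3-methoxyphenyl]methanol | COc1cc(CO)ccc1OCc2ccccc2 | starting material
11 | 1-(benzyloxy)-4-(bromomethyl)-2-methoxybenzene | COc1cc(CBr)ccc1OCc2ccccc2 | intermediate
12 | lithium (4R)-4-[2-(3,4-dimethoxyphenyl)-1,3-dioxolan-2-yl]-4,5-dihydrofuran-2-olate (enolate of 9) | [Li]OC1=C[C@H](CO1)C2(OCCO2)c3ccc(OC)c(OC)c3 | intermediate
13 | (3R,4R)-3-[4-(benzyloxy)-3-methoxybenzyl]-4-[2-(3,4-dimethoxyphenyl)-1,3-dioxolan-2-yl]oxolan-2-one | COc1cc(C[C@H]2C(=O)OC[C@@H]2C3(OCCO3)c4ccc(OC)c(OC)c4)ccc1OCc5ccccc5 | intermediate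
14 | (3R,4R)-4-[2-(3,4-dimethoxyphenyl)-1,3-dioxolan-2-yl]-3-(4-hydroxy-3-methoxybenzyl)oxolan-2-one | COc1cc(C[C@H]2C(=O)OC[C@@H]2C3(OCCO3)c4ccc(OC)c(OC)c4)ccc1O | intermediate
15 | (3R,4R)-4-(3,4-dimethoxybenzoyl)-3-(4-hydroxy-3-methoxybenzyl)oxolan-2-one | COc1cc(C[C@H]2C(=O)OC[C@@H]2C(=O)c3ccc(OC)c(OC)c3)ccc1O | intermediate
16 | dilithium salt of 17 (C7' alkoxide and phenoxide) | COc1cc(C[C@H]2C(=O)OC[C@@H]2[C@H](O[Li])c3ccc(OC)c(OC)c3)ccc1O[Li] | intermediate
17 | (3R,4R)-4-[(S)-(3,4-dimethoxyphenyl)(hydroxy)methyl]-3-(4-hydroxy-3-methoxybenzyl)oxolan-2-one | COc1cc(C[C@H]2C(=O)OC[C@@H]2[C@H](O)c3ccc(OC)c(OC)c3)ccc1O | target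

**Summary**

Total step count: 9. Longest linear sequence: 8 (steps 1–4 and 6–9; step 5 is a one-step side branch).

Steps most likely to fail:

1. Step 4. The catalyst may differentiate the two enantiotopic ring CH2 groups incompletely, because the C3 substituent is a ketal carbon and not the aryl group for which this catalysis is best established; the Lewis acid may also open the dioxolane. Fallback, from 7 back to 9: enantioselective deprotonation of 7 with a C2-symmetric chiral lithium amide (lithium bis(1-phenylethyl)amide, antipode chosen for R) and in situ TESCl in THF at −100 °C should give (R)-triethyl({3-[2-(3,4-dimethoxyphenyl)-1,3-dioxolan-2-yl]cyclobut-1-en-1-yl}oxy)silane F1. Ozonolysis of the enol ether (O3, CH2Cl2/MeOH, −78 °C) with NaBH4 work-up should give (3R)-3-[2-(3,4-dimethoxyphenyl)-1,3-dioxolan-2-yl]-4-hydroxybutanoic acid F2, which should lactonize on acidification to pH 4 to 9. The ring oxygen again ends on the CH2 that was the enol CH carbon.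

2. Step 9. Hydride delivery may show poor facial selectivity if the Felkin preference of the ring is small; the acyl group may migrate from O1 to the new C7' alkoxide, switching to the isomeric γ-lactone; the ketone enolate may lose the ring acyloxy group under the basic conditions. Fallback, from 4 to 17, fixes C7' by catalysis before the lactone exists:
   - Asymmetric transfer hydrogenation of 4 (RuCl(p-cymene)(TsDPEN), antipode chosen for S, HCO2H/Et3N) should give (S)-(3,4-dimethoxyphenyl)(3-methylidenecyclobutyl)methanol F3.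
   - TBSCl/imidazole should give its silyl ether, (S)-tert-butyl[(3,4-dimethoxyphenyl)(3-methylidenecyclobutyl)methoxy]dimethylsilane F4.
   - OsO4/NaIO4 cleavage should give 3-[(S)-(tert-butyldimethylsilyloxy)(3,4-dimethoxyphenyl)methyl]cyclobutan-1-one F5.
   - The Sc-catalysed Baeyer–Villiger oxidation, now a reagent-controlled diastereoselective ring expansion, should give (4R)-4-[(S)-(tert-butyldimethylsilyloxy)(3,4-dimethoxyphenyl)methyl]oxolan-2-one F6.
   - LiHMDS and 11 should give the trans-benzylated lactone (3R,4R)-3-[4-(benzyloxy)-3-methoxybenzyl]-4-[(S)-(tert-butyldimethylsilyloxy)(3,4-dimethoxyphenyl)methyl]oxolan-2-one F7.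
   - H2 over Pd/C should give the phenol (3R,4R)-4-[(S)-(tert-butyldimethylsilyloxy)(3,4-dimethoxyphenyl)methyl]-3-(4-hydroxy-3-methoxybenzyl)oxolan-2-one F8.
   - Acetic-acid-buffered TBAF should give 17.

3. Step 6. C-alkylation of the hindered enolate beside a quaternary ketal carbon may be slow, allowing proton exchange between product and enolate (dialkylation) and Claisen self-condensation. Fallback, from 9 to 14, by aldol condensation, hydrogenation and epimerization:
   - Enolate 12 and commercial 4-(benzyloxy)-3-methoxybenzaldehyde at −78 °C should give the 3,4-trans aldol adduct (4R)-3-{[4-(benzyloxy)-3-methoxyphenyl](hydroxy)methyl}-4-[2-(3,4-dimethoxyphenyl)-1,3-dioxolan-2-yl]oxolan-2-one F9 (carbinol epimers).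
   - MsCl/Et3N should give its methanesulfonate F10.
   - DBU should eliminate F10 to (R,E)-3-[4-(benzyloxy)-3-methoxybenzylidene]-4-[2-(3,4-dimethoxyphenyl)-1,3-dioxolan-2-yl]oxolan-2-one F11.
   - H2 over Pd/C should add hydrogen to the alkene face anti to the C4 substituent and remove the benzyl group, giving the cis lactone (3S,4R)-4-[2-(3,4-dimethoxyphenyl)-1,3-dioxolan-2-yl]-3-(4-hydroxy-3-methoxybenzyl)oxolan-2-one F12.
   - Base equilibration at C3 (NaOMe, MeOH, then acidic work-up) should give the more stable trans isomer 14.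

Further compounds

F1 | step 4 | (R)-triethyl({3-[2-(3,4-dimethoxyphenyl)-1,3-dioxolan-2-yl]cyclobut-1-en-1-yl}oxy)silane | CC[Si](CC)(CC)OC1=C[C@@H](C1)C2(OCCO2)c3ccc(OC)c(OC)c3
F2 | step 4 | (3R)-3-[2-(3,4-dimethoxyphenyl)-1,3-dioxolan-2-yl]-4-hydroxybutanoic acid | OC(=O)C[C@H](CO)C1(OCCO1)c2ccc(OC)c(OC)c2
F3 | step 9 | (S)-(3,4-dimethoxyphenyl)(3-methylidenecyclobutyl)methanol | C=C1CC(C1)[C@H](O)c2ccc(OC)c(OC)c2
F4 | step 9 | (S)-tert-butyl[(3,4-dimethoxyphenyl)(3-methylidenecyclobutyl)methoxy]dimethylsilane | C=C1CC(C1)[C@H](O[Si](C)(C)C(C)(C)C)c2ccc(OC)c(OC)c2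
F5 | step 9 | 3-[(S)-(tert-butyldimethylsilyloxy)(3,4-dimethoxyphenyl)methyl]cyclobutan-1-one | O=C1CC(C1)[C@H](O[Si](C)(C)C(C)(C)C)c2ccc(OC)c(OC)c2
F6 | step 9 | (4R)-4-[(S)-(tert-butyldimethylsilyloxy)(3,4-dimethoxyphenyl)methyl]oxolan-2-one | O=C1OC[C@@H](C1)[C@H](O[Si](C)(C)C(C)(C)C)c2ccc(OC)c(OC)c2
F7 | step 9 | (3R,4R)-3-[4-(benzyloxy)-3-methoxybenzyl]-4-[(S)-(tert-butyldimethylsilyloxy)(3,4-dimethoxyphenyl)methyl]oxolan-2-one | COc1cc(C[C@H]2C(=O)OC[C@@H]2[C@H](O[Si](C)(C)C(C)(C)C)c3ccc(OC)c(OC)c3)ccc1OCc4ccccc4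
F8 | step 9 | (3R,4R)-4-[(S)-(tert-butyldimethylsilyloxy)(3,4-dimethoxyphenyl)methyl]-3-(4-hydroxy-3-methoxybenzyl)oxolan-2-one | COc1cc(C[C@H]2C(=O)OC[C@@H]2[C@H](O[Si](C)(C)C(C)(C)C)c3ccc(OC)c(OC)c3)ccc1O
F9 | step 6 | 3,4-trans-(4R)-3-{[4-(benzyloxy)-3-methoxyphenyl](hydroxy)methyl}-4-[2-(3,4-dimethoxyphenyl)-1,3-dioxolan-2-yl]oxolan-2-one (carbinol epimers) | COc1cc(C(O)[C@H]2C(=O)OC[C@@H]2C3(OCCO3)c4ccc(OC)c(OC)c4)ccc1OCc5ccccc5
F10 | step 6 | methanesulfonate of F9 | COc1cc(C(OS(C)(=O)=O)[C@H]2C(=O)OC[C@@H]2C3(OCCO3)c4ccc(OC)c(OC)c4)ccc1OCc5ccccc5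
F11 | step 6 | (R,E)-3-[4-(benzyloxy)-3-methoxybenzylidene]-4-[2-(3,4-dimethoxyphenyl)-1,3-dioxolan-2-yl]oxolan-2-one | COc1cc(/C=C2/C(=O)OC[C@@H]2C3(OCCO3)c4ccc(OC)c(OC)c4)ccc1OCc5ccccc5
F12 | step 6 | (3S,4R)-4-[2-(3,4-dimethoxyphenyl)-1,3-dioxolan-2-yl]-3-(4-hydroxy-3-methoxybenzyl)oxolan-2-one | COc1cc(C[C@@H]2C(=O)OC[C@@H]2C3(OCCO3)c4ccc(OC)c(OC)c4)ccc1O
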